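**Plan**

1. Retrosynthesis: cut the coumarate ester C–O bond, return the C3 CH2O carbon to a formyl group, then cut the C2–C3 bond of the tetrahydrofuran. This turns the five-membered ring into a seven-membered cyclic vinyl acetal (a 4,5-dihydro-1,3-dioxepine). That is cut further at the benzyl–ring bond (Heck) and at the acetal (aryl aldehyde plus cis-butenediol).
2. Enabling feature: ring oxygen O1 and the aryl group make C2 a latent aryl-stabilised oxocarbenium carbon, and the oxygenated carbon on C3 is a latent enol. The 1,3-related pair O1–C2 / C3–CH=O is the pattern of an acetal carbon bound to an enol-ether oxygen.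
3. Forward: silylated vanillin is acetalised with cis-butenediol, a benzyl Heck reaction installs the benzyl group and the enol ether, and a Lewis acid 1,3 oxygen-to-carbon shift contracts the seven-membered ring to the tetrahydrofuran (the only non-aromatic ring, closed last). Reduction, esterification and desilylation follow.
4. Stereochemistry: C4 comes from the catalyst-controlled Heck step. C2 and C3 are set from C4 in the ring contraction (bond formation anti to benzyl, aryl cis to formyl kinetically), then base epimerises C3 alone to the 2,3-trans-3,4-cis array.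

Key step: step 6

Assumption: the sense of induction of step 5 cannot be read from precedent on other rings, so whichever ligand antipode gives the 5S series is taken, with the sense checked in a first run.

Abbreviations: TIPS = triisopropylsilyl, TBS = tert-butyldimethylsilyl.

Step 1
Reactants: 1 vanillin (4-hydroxy-3-methoxybenzaldehyde)
Product: 2 3-methoxy-4-(triisopropylsilyloxy)benzaldehyde
Conditions: TIPSCl (1.1 equiv), imidazole (2 equiv), DMF, rt
Reagents that add atoms: triisopropylsilyl chloride, CC(C)[Si](Cl)(C(C)C)C(C)C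
Why: Imidazole-mediated silylation masks the phenol with a group that should withstand the carbonate, Lewis acid and hydride steps and fall to fluoride at the end.

Step 2
Reactants: 2 3-methoxy-4-(triisopropylsilyloxy)benzaldehyde
Product: 3 [3-methoxy-4-(triisopropylsilyloxy)phenyl]methanol
Conditions: NaBH4, MeOH/THF, 0 °C
Reagents that add atoms: none
Why: Borohydride reduction of an aryl aldehyde to the benzylic alcohol is chemoselective and should leave the aryl silyl ether intact at 0 °C.

Step 3
Reactants: 3 [3-methoxy-4-(triisopropylsilyloxy)phenyl]methanol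
Product: 4 3-methoxy-4-(triisopropylsilyloxy)benzyl trifluoroacetate
Conditions: (CF3CO)2O, pyridine, CH2Cl2, 0 °C; used without chromatography
Reagents that add atoms: trifluoroacetic anhydride, O=C(OC(=O)C(F)(F)F)C(F)(F)F
Why: O-acylation gives a benzylic ester that ionises readily at zerovalent palladium and whose weakly coordinating counter-ion favours the cationic Heck pathway.

Step 4
Reactants: 2 3-methoxy-4-(triisopropylsilyloxy)benzaldehyde; 5 (Z)-but-2-ene-1,4-diol
Product: 6 2-[3-methoxy-4-(triisopropylsilyloxy)phenyl]-4,7-dihydro-1,3-dioxepine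
Conditions: pyridinium p-toluenesulfonate (5 mol %), benzene, reflux, Dean–Stark trap
Reagents that add atoms: none
Why: Acid-catalysed acetalisation with azeotropic removal of water is the standard entry to 2-aryl-4,7-dihydro-1,3-dioxepines, and the cis alkene pre-organises the diol for seven-membered ring closure.

Step 5
Reactants: 6 2-[3-methoxy-4-(triisopropylsilyloxy)phenyl]-4,7-dihydro-1,3-dioxepine; 4 3-methoxy-4-(triisopropylsilyloxy)benzyl trifluoroacetate
Product: 7 (5S)-2-[3-methoxy-4-(triisopropylsilyloxy)phenyl]-5-[3-methoxy-4-(triisopropylsilyloxy)benzyl]-4,5-dihydro-1,3-dioxepine (both epimers at the acetal carbon C2)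
Conditions: Pd(dba)2 [bis(dibenzylideneacetone)palladium] (5 mol %), BINOL-derived phosphoramidite with a bis(1-phenylethyl)amino group (10 mol %; axis and both stereocentres of like configuration, ligand antipode chosen to give the 5S product), Li2CO3 (2 equiv), N,N-dimethylacetamide, 50 °C
Reagents that add atoms: none
Why: Proposed new method: zerovalent palladium with a monodentate phosphoramidite should insert into the benzylic C–O bond of 4 to give a cationic η3-benzyl palladium trifluoroacetate, which adds syn across the cis alkene of 6 at one of its two enantiotopic carbons (ligand control; attack on either ring face gives the same configuration at C5, only C2 differs), and the only syn β-hydrogen then lies on C7, so β-hydride elimination should deliver the enol ether without touching the new stereocentre; the closest known reaction types are the asymmetric Heck arylation of 4,7-dihydro-1,3-dioxepines with aryl triflates and the asymmetric Mizoroki–Heck reaction of benzyl trifluoroacetates with cyclic olefins.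

Step 6
Reactants: 7 (5S)-2-[3-methoxy-4-(triisopropylsilyloxy)phenyl]-5-[3-methoxy-4-(triisopropylsilyloxy)benzyl]-4,5-dihydro-1,3-dioxepine
Product: 10 (2R,3R,4S)-2-[3-methoxy-4-(triisopropylsilyloxy)phenyl]-4-[3-methoxy-4-(triisopropylsilyloxy)benzyl]tetrahydrofuran-3-carbaldehyde (2,3-trans-3,4-cis), via oxocarbenium silyl enol ether ion pair 8 (not isolated), via kinetic 2,3-cis aldehyde 9 (not isolated)
Conditions: TMSOTf (trimethylsilyl trifluoromethanesulfonate, 10 mol %), CH2Cl2, −78 °C; Et3N (0.3 equiv) at −78 °C; then DBU (1,8-diazabicyclo[5.4.0]undec-7-ene, 0.2 equiv), 0 °C to rt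
Reagents that add atoms: none
Why: TMSOTf should silylate the vinylic acetal oxygen and ionise the C2–O bond to the aryl-stabilised (E)-oxocarbenium ion paired with a (Z)-silyl enol ether (8), whose enol carbon then attacks the oxocarbenium carbon, a 1,3 oxygen-to-carbon shift that makes the C2–C3 bond, frees the formyl group and returns the silyl cation. The closest known reaction type is the Lewis acid mediated ring contraction of 4,5-dihydro-1,3-dioxepines to tetrahydrofuran-3-carbaldehydes (a vinyl acetal rearrangement related to the Petasis–Ferrier and Mukaiyama aldol reactions). The tetrahydrofuran closes in a 5-(enolexo)-endo-trig mode, which is tolerated for oxocarbenium electrophiles because the cation can tilt out of plane. C3 is controlled by the benzyl-bearing C4, since with the C4–H eclipsing the enol double bond (allylic 1,3-strain) the electrophile adds to the face anti to benzyl (3,4-trans), and C2 is controlled by the compact synclinal ion-pair arrangement that places aryl cis to formyl (the kinetic 2,3-cis preference of this ring contraction), so aryl and benzyl should end up trans as in 9. DBU should then invert only the enolisable C3, trading the aryl/formyl contact for a smaller formyl/benzyl contact to give the 2,3-trans-3,4-cis aldehyde 10. The step needs C–C rather than C–O recombination and no re-ionisation at C2: the first is secured because O-recombination only regenerates 7 while C-attack is irreversible at −78 °C, the second by catalytic acid, low temperature and the amine quench before warming.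

Step 7
Reactants: 10 (2R,3R,4S)-2-[3-methoxy-4-(triisopropylsilyloxy)phenyl]-4-[3-methoxy-4-(triisopropylsilyloxy)benzyl]tetrahydrofuran-3-carbaldehyde
Product: 11 [(2R,3S,4S)-2-[3-methoxy-4-(triisopropylsilyloxy)phenyl]-4-[3-methoxy-4-(triisopropylsilyloxy)benzyl]tetrahydrofuran-3-yl]methanol
Conditions: NaBH4, MeOH/THF, 0 °C
Reagents that add atoms: none
Why: Borohydride reduction of the aldehyde to the primary alcohol should leave all three stereocentres untouched and removes the enolisable position, fixing the 2,3-trans-3,4-cis array (the C3 descriptor changes only through the priority rules).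

Step 8
Reactants: 12 (E)-4-hydroxycinnamic acid (p-coumaric acid)
Product: 14 (E)-4-(tert-butyldimethylsilyloxy)cinnamic acid, via bis-silylated coumarate 13 (not isolated)
Conditions: TBSCl (2.3 equiv), imidazole (5 equiv), DMF, rt; then AcOH/THF/H2O, rt
Reagents that add atoms: tert-butyldimethylsilyl chloride, CC(C)(C)[Si](C)(C)Cl
Why: Exhaustive silylation followed by selective hydrolysis of the far more labile silyl ester should leave the phenol protected and the acid free for coupling.

Step 9
Reactants: 11 [(2R,3S,4S)-2-[3-methoxy-4-(triisopropylsilyloxy)phenyl]-4-[3-methoxy-4-(triisopropylsilyloxy)benzyl]tetrahydrofuran-3-yl]methanol; 14 (E)-4-(tert-butyldimethylsilyloxy)cinnamic acid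
Product: 15 [(2R,3S,4S)-2-[3-methoxy-4-(triisopropylsilyloxy)phenyl]-4-[3-methoxy-4-(triisopropylsilyloxy)benzyl]tetrahydrofuran-3-yl]methyl (E)-3-[4-(tert-butyldimethylsilyloxy)phenyl]prop-2-enoate
Conditions: N,N'-dicyclohexylcarbodiimide (1.2 equiv), 4-dimethylaminopyridine (0.1 equiv), CH2Cl2, 0 °C to rt
Reagents that add atoms: none
Why: Steglich esterification (carbodiimide activation, acyl transfer by the aminopyridine) should acylate the only free hydroxyl, the primary alcohol, without isomerising the E alkene.

Step 10
Reactants: 15 [(2R,3S,4S)-2-[3-methoxy-4-(triisopropylsilyloxy)phenyl]-4-[3-methoxy-4-(triisopropylsilyloxy)benzyl]tetrahydrofuran-3-yl]methyl (E)-3-[4-(tert-butyldimethylsilyloxy)phenyl]prop-2-enoate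
Product: 16 lariciresinol p-coumarate, [(2R,3S,4S)-4-(4-hydroxy-3-methoxybenzyl)-2-(4-hydroxy-3-methoxyphenyl)tetrahydrofuran-3-yl]methyl (E)-3-(4-hydroxyphenyl)prop-2-enoate
Conditions: Bu4NF (3.3 equiv), AcOH (3.3 equiv), THF, 0 °C
Reagents that add atoms: none
Why: Acetic acid-buffered fluoride should cleave the three aryl silyl ethers (Si–F bond formation, phenoxide leaving groups) under conditions mild enough for the cinnamate ester and the acid-sensitive benzylic ether.

**Compound list**

1 | vanillin (4-hydroxy-3-methoxybenzaldehyde) | COc1cc(C=O)ccc1O | starting material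
2 | 3-methoxy-4-(triisopropylsilyloxy)benzaldehyde | COc1cc(C=O)ccc1O[Si](C(C)C)(C(C)C)C(C)C | intermediate
3 | [3-methoxy-4-(triisopropylsilyloxy)phenyl]methanol | COc1cc(CO)ccc1O[Si](C(C)C)(C(C)C)C(C)C | intermediate
4 | 3-methoxy-4-(triisopropylsilyloxy)benzyl trifluoroacetate | COc1cc(COC(=O)C(F)(F)F)ccc1O[Si](C(C)C)(C(C)C)C(C)C | intermediate
5 | (Z)-but-2-ene-1,4-diol | OC/C=C\CO | starting material
6 | 2-[3-methoxy-4-(triisopropylsilyloxy)phenyl]-4,7-dihydro-1,3-dioxepine | COc1cc(C2OC/C=C\CO2)ccc1O[Si](C(C)C)(C(C)C)C(C)C | intermediate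
7 | (5S)-2-[3-methoxy-4-(triisopropylsilyloxy)phenyl]-5-[3-methoxy-4-(triisopropylsilyloxy)benzyl]-4,5-dihydro-1,3-dioxepine, both C2 epimers | COc1cc(C[C@@H]2COC(c3ccc(O[Si](C(C)C)(C(C)C)C(C)C)c(OC)c3)OC=C2)ccc1O[Si](C(C)C)(C(C)C)C(C)C | intermediate
8 | ion pair: (E)-oxocarbenium triflate of aldehyde 2 O-alkylated by the (2S,3Z)-2-benzyl-4-(trimethylsilyloxy)but-3-enyl chain (benzyl = 3-methoxy-4-(triisopropylsilyloxy)benzyl) | COc1cc(C[C@H](C/[O+]=C/c2ccc(O[Si](C(C)C)(C(C)C)C(C)C)c(OC)c2)/C=C\O[Si](C)(C)C)ccc1O[Si](C(C)C)(C(C)C)C(C)C.[O-]S(=O)(=O)C(F)(F)F | intermediate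
9 | (2R,3S,4S)-2-[3-methoxy-4-(triisopropylsilyloxy)phenyl]-4-[3-methoxy-4-(triisopropylsilyloxy)benzyl]tetrahydrofuran-3-carbaldehyde (2,3-cis-3,4-trans) | COc1cc(C[C@@H]2CO[C@@H](c3ccc(O[Si](C(C)C)(C(C)C)C(C)C)c(OC)c3)[C@H]2C=O)ccc1O[Si](C(C)C)(C(C)C)C(C)C | intermediate
10 | (2R,3R,4S)-2-[3-methoxy-4-(triisopropylsilyloxy)phenyl]-4-[3-methoxy-4-(triisopropylsilyloxy)benzyl]tetrahydrofuran-3-carbaldehyde (2,3-trans-3,4-cis) | COc1cc(C[C@@H]2CO[C@@H](c3ccc(O[Si](C(C)C)(C(C)C)C(C)C)c(OC)c3)[C@@H]2C=O)ccc1O[Si](C(C)C)(C(C)C)C(C)C | intermediate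
11 | [(2R,3S,4S)-2-[3-methoxy-4-(triisopropylsilyloxy)phenyl]-4-[3-methoxy-4-(triisopropylsilyloxy)benzyl]tetrahydrofuran-3-yl]methanol | COc1cc(C[C@@H]2CO[C@@H](c3ccc(O[Si](C(C)C)(C(C)C)C(C)C)c(OC)c3)[C@@H]2CO)ccc1O[Si](C(C)C)(C(C)C)C(C)C | intermediate
12 | (E)-4-hydroxycinnamic acid (p-coumaric acid) | OC(=O)/C=C/c1ccc(O)cc1 | starting material
13 | tert-butyldimethylsilyl (E)-4-(tert-butyldimethylsilyloxy)cinnamate | CC(C)(C)[Si](C)(C)OC(=O)/C=C/c1ccc(O[Si](C)(C)C(C)(C)C)cc1 | intermediate
14 | (E)-4-(tert-butyldimethylsilyloxy)cinnamic acid | OC(=O)/C=C/c1ccc(O[Si](C)(C)C(C)(C)C)cc1 | intermediate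
15 | [(2R,3S,4S)-2-[3-methoxy-4-(triisopropylsilyloxy)phenyl]-4-[3-methoxy-4-(triisopropylsilyloxy)benzyl]tetrahydrofuran-3-yl]methyl (E)-3-[4-(tert-butyldimethylsilyloxy)phenyl]prop-2-enoate | COc1cc(C[C@@H]2CO[C@@H](c3ccc(O[Si](C(C)C)(C(C)C)C(C)C)c(OC)c3)[C@@H]2COC(=O)/C=C/c2ccc(O[Si](C)(C)C(C)(C)C)cc2)ccc1O[Si](C(C)C)(C(C)C)C(C)C | intermediate
16 | lariciresinol p-coumarate, [(2R,3S,4S)-4-(4-hydroxy-3-methoxybenzyl)-2-(4-hydroxy-3-methoxyphenyl)tetrahydrofuran-3-yl]methyl (E)-3-(4-hydroxyphenyl)prop-2-enoate | COc1cc(C[C@@H]2CO[C@@H](c3ccc(O)c(OC)c3)[C@@H]2COC(=O)/C=C/c2ccc(O)cc2)ccc1O | target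

**Step count**

Total steps: 10. Longest linear sequence: 8 steps (1 → 2 → 3 → 4 → 7 → 10 → 11 → 15 → 16).

**Steps most likely to fail**

Step 5 (proposed new method). Carbopalladation of the ring alkene may be outrun by homocoupling or reduction of the electron-rich benzyl electrophile, discrimination of the two enantiotopic alkene carbons may be poor, and palladium hydride may move the double bond further. The fallback uses known reaction types only; it sets out from alcohol 3 and aldehyde 2 and comes back at alcohol 11. Alcohol 3 would be converted (CBr4, PPh3, CH2Cl2, 0 °C) into 4-(bromomethyl)-2-methoxyphenyl triisopropylsilyl ether F1. Zinc insertion (Zn, LiCl, THF) would give [3-methoxy-4-(triisopropylsilyloxy)benzyl]zinc bromide F2, and Negishi coupling with commercial 4-bromofuran-2(5H)-one (Pd(PPh3)4, THF) would give 4-[3-methoxy-4-(triisopropylsilyloxy)benzyl]furan-2(5H)-one F3. Asymmetric conjugate reduction with a monovalent copper hydride catalyst (CuCl, NaOtBu, the p-tol-BINAP antipode that gives the S product, polymethylhydrosiloxane) would give (4S)-4-[3-methoxy-4-(triisopropylsilyloxy)benzyl]dihydrofuran-2(3H)-one F4. Its lithium enolate (LiN(iPr)2, THF, −78 °C) should add to aldehyde 2 anti to the benzyl group to give the trans aldol lactone (3R,4S)-3-{hydroxy[3-methoxy-4-(triisopropylsilyloxy)phenyl]methyl}-4-[3-methoxy-4-(triisopropylsilyloxy)benzyl]dihydrofuran-2(3H)-one F5 as carbinol epimers. LiBH4 would reduce it to (2S,3S)-2-{hydroxy[3-methoxy-4-(triisopropylsilyloxy)phenyl]methyl}-3-[3-methoxy-4-(triisopropylsilyloxy)benzyl]butane-1,4-diol F6. Catalytic camphorsulfonic acid (CH2Cl2, 0 °C) should then ionise the benzylic carbinol, so that the primary hydroxyl of the benzyl-bearing branch closes the tetrahydrofuran trans to the C3 substituent and gives 11.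

Step 6 (key step). Facial selectivity at the oxocarbenium carbon relative to C4 may be low (an antiperiplanar transition state would lead to the all-trans series). The Lewis acid may re-ionise the benzylic C2–O bond of the product, followed by Friedel–Crafts attack of the benzyl ring. The C3 equilibrium may be less one-sided than expected, or β-elimination may open the ring during the base treatment. The fallback sets out from 7 and comes back at 11. Mild aqueous acid (oxalic acid, wet THF) would hydrolyse the enol acetal to (4S)-4-[3-methoxy-4-(triisopropylsilyloxy)benzyl]tetrahydrofuran-2-ol F7 and return aldehyde 2 for re-use. Oxidation (2,2,6,6-tetramethylpiperidin-1-oxyl, PhI(OAc)2, CH2Cl2) would give lactone F4. The aldol, reduction and acid cyclisation described for the first fallback would then lead through F5 and F6 to 11. In this variant C3 is fixed by trans alkylation of the lactone and C2 by the benzylic etherification.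

Step 10. Basic fluoride may cleave or shift the cinnamate ester, phenoxide formation may trigger opening of the p-oxybenzylic ether, and the hindered silyl groups may come off incompletely. The fallback sets out from 11 and comes back at 16 with the ester formed last. Desilylation of 11 (Bu4NF, AcOH, THF) would give 4-[(2R,3S,4S)-4-(4-hydroxy-3-methoxybenzyl)-3-(hydroxymethyl)tetrahydrofuran-2-yl]-2-methoxyphenol F8. Mitsunobu esterification (PPh3, diisopropyl azodicarboxylate, THF, 0 °C) with unprotected p-coumaric acid 12 should then acylate the primary alcohol selectively, because the carboxylic acid is far more acidic than the phenols.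

**Further compounds**

F1 | step 5 | 4-(bromomethyl)-2-methoxyphenyl triisopropylsilyl ether | COc1cc(CBr)ccc1O[Si](C(C)C)(C(C)C)C(C)C
F2 | step 5 | [3-methoxy-4-(triisopropylsilyloxy)benzyl]zinc bromide | COc1cc(C[Zn]Br)ccc1O[Si](C(C)C)(C(C)C)C(C)C
F3 | step 5 | 4-[3-methoxy-4-(triisopropylsilyloxy)benzyl]furan-2(5H)-one | COc1cc(CC2=CC(=O)OC2)ccc1O[Si](C(C)C)(C(C)C)C(C)C
F4 | step 5 | (4S)-4-[3-methoxy-4-(triisopropylsilyloxy)benzyl]dihydrofuran-2(3H)-one | COc1cc(C[C@H]2CC(=O)OC2)ccc1O[Si](C(C)C)(C(C)C)C(C)C
F5 | step 5 | (3R,4S)-3-{hydroxy[3-methoxy-4-(triisopropylsilyloxy)phenyl]methyl}-4-[3-methoxy-4-(triisopropylsilyloxy)benzyl]dihydrofuran-2(3H)-one, carbinol epimers | COc1cc(C[C@@H]2COC(=O)[C@H]2C(O)c2ccc(O[Si](C(C)C)(C(C)C)C(C)C)c(OC)c2)ccc1O[Si](C(C)C)(C(C)C)C(C)C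
F6 | step 5 | (2S,3S)-2-{hydroxy[3-methoxy-4-(triisopropylsilyloxy)phenyl]methyl}-3-[3-methoxy-4-(triisopropylsilyloxy)benzyl]butane-1,4-diol, carbinol epimers | COc1cc(C[C@H](CO)[C@@H](CO)C(O)c2ccc(O[Si](C(C)C)(C(C)C)C(C)C)c(OC)c2)ccc1O[Si](C(C)C)(C(C)C)C(C)C
F7 | step 6 | (4S)-4-[3-methoxy-4-(triisopropylsilyloxy)benzyl]tetrahydrofuran-2-ol, both anomers | COc1cc(C[C@H]2CC(O)OC2)ccc1O[Si](C(C)C)(C(C)C)C(C)C
F8 | step 10 | 4-[(2R,3S,4S)-4-(4-hydroxy-3-methoxybenzyl)-3-(hydroxymethyl)tetrahydrofuran-2-yl]-2-methoxyphenol | COc1cc(C[C@@H]2CO[C@@H](c3ccc(O)c(OC)c3)[C@@H]2CO)ccc1O
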